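## Analysis of the target

The target is a monocyclic 1,2-dioxane (O1–O2–C3–C4–C5–C6). C6 is a peroxyketal carbon carrying a methoxy group and a (6E)-hexadec-6-en-4-yn-1-yl chain, and C3 carries a CH2CO2H arm. There are two stereocentres, C3 (S) and C6 (R), in a 1,4-relation across the ring. The methoxy group and the acetic acid arm are cis, so in the chair the arm and the long chain are equatorial and the methoxy group is axial, the arrangement favoured by the anomeric effect of O1. The sensitive elements are the O–O bond (reductants, low-valent metals, warm phosphines), the C3–H next to the peroxide and β to the carboxyl (base-induced Kornblum–DeLaMare cleavage or retro-oxa-Michael opening), the acid-labile peroxyketal and the conjugated (E)-enyne. The real difficulty is C3, a secondary peroxy-bearing carbon with no neighbouring handle, which must be made as one enantiomer while the O–O bond is introduced; C6 can be corrected thermodynamically once C3 is secure. The strategy rests on reading C3 and C6 as two 1,4-related carbons spanned by O1–O2, and the C3 arm plus the C6 methoxy oxygen as the two ends of a cut two-carbon bridge C3–CH2–C(=O)–C6. The ring is then the core of a 2,3-dioxabicyclo[2.2.2]octanone, the oxidised adduct of dioxygen with a cyclohexa-1,3-diene.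

## Retrosynthetic reasoning

**24 to 23, then 23 to 19 + 22.** The free acid is released last from methyl ester 23, because a carboxylate β to the peroxide should not be carried through metal-mediated steps. The chain is cut at the C(sp)–C(sp2) bond between alkyne and alkene. This keeps the electron-rich alkene away from every oxidation and leaves a short peroxide-bearing alkyne 19 and a simple (E)-iodoalkene 22 for a room-temperature Sonogashira coupling.

**19 to 18.** The terminal alkyne is masked as its triisopropylsilyl derivative 18. The cap is needed so that hydroboration, transfer hydrogenation and peracid steps see only a hindered internal alkyne.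

**18 to 16.** The C6–OMe bond and the ester O–Me bond are cut together. Both oxygens are tied into one lactone in 16, in which C6 is an acyloxy peroxyketal carbon. The forward step is an acidic methanolysis through a peroxycarbenium ion. It must give axial methoxy, which the anomeric effect and the equatorial C3 arm both favour.

**16 to 15.** Removing the ring oxygen of the lactone restores a C6–C(=O) bond and gives bicyclic ketone 15. The forward Baeyer–Villiger oxidation must migrate the peroxy-bearing bridgehead and not the methylene. This is the point where the carbocyclic bridge is excised.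

**15 to 14 to 13.** The ketone comes from carbinol 14 and the saturated C4–C5 unit from the alkene of 13. The carbinol is kept until after the cycloaddition because it is the only stereocontrol element for that step, and it is erased once it has done its work.

**13 to 12.** The two C–O bonds at the bridgeheads are cut, which reveals dienol 12 and a [4+2] photo-oxygenation. This is the one disconnection that makes the O–O ring and both ring stereocentres at once, from a carbocycle whose single stereocentre is an ordinary secondary alcohol.

**12 to 11 to 10.** The C4=C5 double bond of 12 is traced to an allylic acetate in 11 (1,4-elimination through a π-allyl palladium complex). The carbinol of 11 is traced to enone 10 by a catalyst-controlled reduction. The C1 configuration is therefore not left to 1,4-induction by the remote acetate. The acetate stereocentre only ensures that 11 is a single diastereomer, and it is planarised in the elimination.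

**10 to 8 + 4, 8 to 5, 4 to 1 + 2, 22 to 20.** The C2–chain bond is cut as a B-alkyl Suzuki–Miyaura coupling between iodoenone 8 and the borane 9 made from enyne 4. Iodoenone 8 goes back through enone 7 and monoacetate 6 to meso-diacetate 5 by enzymatic desymmetrisation. Enyne 4 comes from 1 and 2 by allylation of acetylide 3. Iodoalkene 22 comes from alkyne 20 by hydrozirconation–iodination through 21.

## Alternatives that were turned down

**Alternative 1:** The ring is cut at C4–C5, C3–O2 and O1–C6. In the forward sense the α-keto radical from 1-bromohept-6-yn-2-one A1 adds to methyl but-3-enoate A2, the new C3 radical captures dioxygen A3, and the peroxy terminus closes onto the ketone to give the 1,2-dioxan-3-ol A4.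
- For: it is far shorter than the chosen route. The whole ring arises in one operation from two small fragments, and the hemiketal can be methylated under thermodynamic control to the correct relative configuration.
- Against: A4 is formed as the racemate and nothing in the radical chain can bias C3, so a resolution costing half the material would be unavoidable. The α-keto radical is also trapped by A3 in competition with its addition to the unactivated alkene. A2 has doubly activated C–H bonds that peroxyl radicals abstract, and the free alkyne of A1 can cyclise onto the radical.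
- Comparison: on step economy it is clearly stronger. The chosen strategy offers control of absolute configuration, which this target requires.

**Alternative 2:** The ring is cut at C4=C5 of a dihydrodioxine. A second-generation ruthenium metathesis catalyst would close the acyclic mixed peroxyketal diene A5 to the 3-methoxy-3,6-dihydro-1,2-dioxine A6.
- For: ring-closing metathesis across a dialkyl peroxide tether is a reasonable reaction. The route is convergent and modular in the chain, and it avoids both the Baeyer–Villiger regiochemistry question and the fragile dienol 12; on those points it is stronger.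
- Against: A5 needs an enantiopure secondary allylic hydroperoxide, which is hard to obtain without racemisation. Its ketal carbon is an acyclic stereocentre that cannot be controlled when the peroxyketal is formed. A6 is a 3,6-dihydro-1,2-dioxine with a C–H next to oxygen, the substrate class most prone to base- or metal-induced cleavage to γ-hydroxy enones. Its allylic peroxyketal also ionises easily. After closure the route still needs alkene reduction, O-desilylation and a two-stage oxidation of the side arm to the acid beside an O–O bond.
- Comparison: the step count is no lower. The chosen route sets both ring centres in one event from a carbinol made by a dependable asymmetric reduction.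

**Alternative 3:** The ring is cut at C3–C4. A primary radical generated from bromide A7 would add 6-exo-trig to the β-carbon of its (E)-β-peroxy acryloyl oxazolidinone, and a silane hydrogen donor would reduce the resulting α-acyl radical to A8.
- For: the methoxy ketal and the acid oxidation level are already in place, the auxiliary can be hydrolysed directly to the acid with no ester detour, and the finish is short. On those points it is as strong or stronger.
- Against: open-shell intermediates are generated beside an O–O bond. Silyl radicals attack peroxides. The cyclised α-acyl radical sits β to a peroxide oxygen and can collapse to an epoxide by intramolecular substitution at oxygen before it is reduced. Induction at C3 from an auxiliary three atoms away needs a chelating Lewis acid, which endangers the acid-labile acyclic peroxyketal. The ketal carbon of A7 is uncontrolled (correctable later), and the auxiliary is stoichiometric.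
- Comparison: the chosen strategy forms the peroxide ring by a closed-shell pericyclic step and takes C3 from a catalytic asymmetric reduction, at the price of more steps that carry the O–O bond.

Key step: step 8

Assumption: the lipase of step 2 is taken to hydrolyse the acetate on the (R)-configured carbon of 5. An enzyme of the opposite preference gives the same 6 when run as a mono-acetylation of the corresponding meso-diol. In either case the configuration at C1 of 12 rests on the catalyst of step 6.

## Route

Step 1
Reactants: 1 (triisopropylsilyl)acetylene; 2 allyl bromide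
Product: 4 triisopropyl(pent-4-en-1-yn-1-yl)silane, via lithium (triisopropylsilyl)acetylide 3 (not isolated)
Conditions: n-BuLi, THF, −78 °C; then CuBr·SMe2 (10 mol%), 2, −78 °C → rt
Reagents that add atoms: none
Why: Copper-catalysed allylation of a metal acetylide gives the skipped enyne; the low temperature and the absence of excess base should prevent isomerisation to the conjugated enyne.

Step 2
Reactants: 5 cis-1,4-diacetoxycyclohex-2-ene (meso)
Product: 6 (1R,4S)-4-acetoxycyclohex-2-en-1-ol
Conditions: Candida antarctica lipase B (immobilised), phosphate buffer pH 7, rt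
Reagents that add atoms: none
Why: Enzymatic desymmetrisation of a meso-diacetate by hydrolysis of one enantiotopic ester; it sets the acetoxy-bearing carbon (S), which later makes the reduction product a single diastereomer.

Step 3
Reactants: 6 (1R,4S)-4-acetoxycyclohex-2-en-1-ol
Product: 7 (4S)-4-acetoxycyclohex-2-en-1-one
Conditions: Dess–Martin periodinane, CH2Cl2, 0 °C → rt
Reagents that add atoms: none
Why: Dess–Martin oxidation of a secondary allylic alcohol to the enone under neutral conditions; the acetoxy stereocentre is not touched.

Step 4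
Reactants: 7 (4S)-4-acetoxycyclohex-2-en-1-one
Product: 8 (4S)-4-acetoxy-2-iodocyclohex-2-en-1-one
Conditions: I2, pyridine, CH2Cl2, 0 °C → rt
Reagents that add atoms: iodine, II
Why: α-Iodination of an enone by conjugate addition of pyridine, iodination of the enolate and elimination; it places the halide on C2, the carbon that must carry the chain.

Step 5
Reactants: 4 triisopropyl(pent-4-en-1-yn-1-yl)silane; 8 (4S)-4-acetoxy-2-iodocyclohex-2-en-1-one
Product: 10 (4S)-4-acetoxy-2-[5-(triisopropylsilyl)pent-4-yn-1-yl]cyclohex-2-en-1-one, via B-alkyl-9-borabicyclononane 9 (not isolated)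
Conditions: 4, 9-BBN-H, THF, 0 °C → rt; then 8, PdCl2(dppf) (5 mol%), AsPh3 (5 mol%), K3PO4 (aq), DMF, rt
Reagents that add atoms: none
Why: 9-BBN hydroborates the terminal alkene of 4 and leaves the hindered silyl alkyne; the B-alkyl Suzuki–Miyaura coupling of such a borane with a 2-iodoenone is an established C(sp3)–C(sp2) coupling that runs at room temperature with a mild base, so the acetate should survive.

Step 6
Reactants: 10 (4S)-4-acetoxy-2-[5-(triisopropylsilyl)pent-4-yn-1-yl]cyclohex-2-en-1-one
Product: 11 (1S,4S)-4-acetoxy-2-[5-(triisopropylsilyl)pent-4-yn-1-yl]cyclohex-2-en-1-ol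
Conditions: (R)-2-methyl-CBS-oxazaborolidine (20 mol%), catecholborane, toluene, −78 °C
Reagents that add atoms: none
Why: Corey–Bakshi–Shibata reduction; the C2-substituted alkenyl carbon acts as the large group, so the (R)-catalyst should give the (1S)-carbinol under reagent control, trans to the acetate. Any (1R) epimer is a diastereomer at this stage and can be removed by chromatography, and erosion at the acetoxy carbon would not affect the enantiomeric purity of 12 because that carbon is planarised in step 7.

Step 7
Reactants: 11 (1S,4S)-4-acetoxy-2-[5-(triisopropylsilyl)pent-4-yn-1-yl]cyclohex-2-en-1-ol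
Product: 12 (1S)-2-[5-(triisopropylsilyl)pent-4-yn-1-yl]cyclohexa-2,4-dien-1-ol
Conditions: Pd(PPh3)4 (5 mol%), Et3N, THF, 60 °C
Reagents that add atoms: none
Why: Zerovalent palladium ionises the allylic acetate to a π-allyl complex over C2–C3–C4 with the metal anti to the departed acetate; the metal should sit at the less hindered C4 terminus and lose the syn hydrogen of C5, giving the conjugated diene (Tsuji–Trost-type 1,4-elimination). In the trans isomer the C1 hydrogen lies on the face away from the metal, which closes the path to the enol, and triethylamine keeps the medium basic because the dienol (an arene hydrate) loses water under acid.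

Step 8
Reactants: 12 (1S)-2-[5-(triisopropylsilyl)pent-4-yn-1-yl]cyclohexa-2,4-dien-1-ol
Product: 13 (1R,4R,7S)-1-[5-(triisopropylsilyl)pent-4-yn-1-yl]-2,3-dioxabicyclo[2.2.2]oct-5-en-7-ol (hydroxyl syn to the O–O bridge)
Conditions: O2, 5,10,15,20-tetraphenylporphyrin (cat.), visible light, CCl4, solid NaHCO3, 0 °C
Reagents that add atoms: oxygen, O=O
Why: Sensitised oxygen in its singlet state adds to the s-cis-locked diene C2=C3–C4=C5 of 12 in a concerted, suprafacial [4+2] cycloaddition that forms C2–O and C5–O together; the closest known reaction type is the photo-oxygenation of cyclohexa-1,3-dienes to 2,3-dioxabicyclo[2.2.2]oct-5-enes. The one new ring, the six-membered 3,6-dihydro-1,2-dioxine ring (C1, O2, O3, C4, C5, C6 of 13), is closed by this cycloaddition across the diene termini, and the C7–C8 bridge is what remains of the carbocycle. The two new stereocentres are the bridgeheads C1 and C4: their mutual relation is fixed by the suprafacial mode of addition, and their absolute sense by the face of the diene that is attacked, which the (S)-carbinol C7 controls. The C2 side chain pushes the hydroxyl into the pseudo-axial position (relief of allylic 1,2-strain), from where it can hydrogen-bond to the incoming electrophilic oxygen and steer it to its own face, as in hydroxy-directed photo-oxygenations of chiral allylic and dienylic alcohols; the non-polar, non-hydrogen-bonding solvent is chosen so that this contact is not broken. The step needs facial selectivity and chemoselectivity: the cisoid cyclic diene should react much faster by cycloaddition than any allylic C–H by the ene mode, and the silyl-capped alkyne is inert to singlet oxygen. The adduct with the hydroxyl anti to the peroxide bridge is a diastereomer at this stage and must be removed by chromatography before the carbinol is oxidised, since it would otherwise lead to the enantiomeric ketone. Low temperature, the solid buffer and amine-free handling guard the dienol against dehydration and the unsaturated endoperoxide against rearrangement.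

Step 9
Reactants: 13 (1R,4R,7S)-1-[5-(triisopropylsilyl)pent-4-yn-1-yl]-2,3-dioxabicyclo[2.2.2]oct-5-en-7-ol
Product: 14 (1R,4S,6S)-1-[5-(triisopropylsilyl)pent-4-yn-1-yl]-2,3-dioxabicyclo[2.2.2]octan-6-ol
Conditions: KO2C–N=N–CO2K, AcOH, MeOH/CH2Cl2, −40 → 0 °C
Reagents that add atoms: none
Why: Diimide, generated from the azodicarboxylate salt and acetic acid, transfers two hydrogens to the strained bicyclic alkene in a concerted syn fashion without touching the O–O bond; the hindered silyl alkyne should be far slower. The change of the C4 descriptor comes from a change of substituent priorities only.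

Step 10
Reactants: 14 (1R,4S,6S)-1-[5-(triisopropylsilyl)pent-4-yn-1-yl]-2,3-dioxabicyclo[2.2.2]octan-6-ol
Product: 15 (1R,4S)-1-[5-(triisopropylsilyl)pent-4-yn-1-yl]-2,3-dioxabicyclo[2.2.2]octan-6-one
Conditions: Dess–Martin periodinane, NaHCO3, CH2Cl2, 0 °C
Reagents that add atoms: none
Why: Dess–Martin oxidation under buffered, amine-free conditions gives the ketone; soluble bases are avoided because the C4 hydrogen and the C5 methylene make the peroxide prone to Kornblum–DeLaMare-type and β-elimination cleavage. The carbinol stereocentre, its directing work done, is erased.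

Step 11
Reactants: 15 (1R,4S)-1-[5-(triisopropylsilyl)pent-4-yn-1-yl]-2,3-dioxabicyclo[2.2.2]octan-6-one
Product: 16 (1R,5S)-1-[5-(triisopropylsilyl)pent-4-yn-1-yl]-2,6,7-trioxabicyclo[3.2.2]nonan-3-one
Conditions: mCPBA, NaHCO3, CH2Cl2, 0 °C → rt
Reagents that add atoms: meta-chloroperoxybenzoic acid, O=C(OO)c1cccc(Cl)c1
Why: Baeyer–Villiger oxidation; in the Criegee adduct the bridgehead C1 (tertiary and α-oxygen-substituted) should migrate in preference to the methylene C5, as bridgehead and α-alkoxy carbons do in bicyclic ketones. It migrates with retention, so oxygen is inserted between C1 and the carbonyl and C1 becomes an acyloxy peroxyketal carbon.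

Step 12
Reactants: 16 (1R,5S)-1-[5-(triisopropylsilyl)pent-4-yn-1-yl]-2,6,7-trioxabicyclo[3.2.2]nonan-3-one
Product: 18 methyl 2-[(3S,6R)-6-methoxy-6-[5-(triisopropylsilyl)pent-4-yn-1-yl]-1,2-dioxan-3-yl]acetate, via methoxy peroxyketal acid 17 (not isolated)
Conditions: TsOH·H2O (10 mol%), MeOH, 0 °C → rt
Reagents that add atoms: methanol, CO
Why: Acid ionises the acyloxy peroxyketal to a peroxycarbenium ion and frees the carboxylic acid arm; methanol adds to the cation to give the ketal with axial methoxy (anomeric stabilisation, chain equatorial), that is cis to the equatorial arm on C3, and the acid is esterified in the same medium (Fischer esterification). The ketal exchange is reversible, so C6 settles under thermodynamic control governed by C3, while C3 itself is never touched.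

Step 13
Reactants: 18 methyl 2-[(3S,6R)-6-methoxy-6-[5-(triisopropylsilyl)pent-4-yn-1-yl]-1,2-dioxan-3-yl]acetate
Product: 19 methyl 2-[(3S,6R)-6-methoxy-6-(pent-4-yn-1-yl)-1,2-dioxan-3-yl]acetate
Conditions: Bu4NF, AcOH, THF, 0 °C → rt
Reagents that add atoms: none
Why: Fluoride-mediated protodesilylation of the alkynylsilane; buffering with acetic acid keeps the medium from becoming basic enough to open the β-peroxy ester by retro-oxa-Michael reaction.

Step 14
Reactants: 20 undec-1-yne
Product: 22 (E)-1-iodoundec-1-ene, via (E)-undecenylzirconocene chloride 21 (not isolated)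
Conditions: Cp2Zr(H)Cl, THF, rt; then I2, 0 °C
Reagents that add atoms: iodine, II
Why: Hydrozirconation of the terminal alkyne with the Schwartz reagent is syn and places zirconium on the terminal carbon; iodinolysis of the C–Zr bond goes with retention and gives the (E)-iodoalkene.

Step 15
Reactants: 19 methyl 2-[(3S,6R)-6-methoxy-6-(pent-4-yn-1-yl)-1,2-dioxan-3-yl]acetate; 22 (E)-1-iodoundec-1-ene
Product: 23 methyl 2-[(3S,6R)-6-[(6E)-hexadec-6-en-4-yn-1-yl]-6-methoxy-1,2-dioxan-3-yl]acetate
Conditions: PdCl2(PPh3)2 (5 mol%), CuI (10 mol%), Et3N, THF, rt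
Reagents that add atoms: none
Why: Sonogashira coupling of a terminal alkyne with an (E)-alkenyl iodide at room temperature, with retention of alkene geometry; a saturated 1,2-dioxane should tolerate the palladium, monovalent copper and amine at ambient temperature for the short time needed.

Step 16
Reactants: 23 methyl 2-[(3S,6R)-6-[(6E)-hexadec-6-en-4-yn-1-yl]-6-methoxy-1,2-dioxan-3-yl]acetate
Product: 24 2-[(3S,6R)-6-[(6E)-hexadec-6-en-4-yn-1-yl]-6-methoxy-1,2-dioxan-3-yl]acetic acid
Conditions: LiOH, THF/H2O, 0 °C; then aq. H3PO4 to pH 4, 0 °C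
Reagents that add atoms: lithium hydroxide, [Li+].[OH-]
Why: Saponification of the methyl ester at low temperature followed by mild acidification, so that the peroxyketal is not hydrolysed. Should the β-peroxy carboxylate open and reclose by oxa-Michael addition, the ring should return to the same, more stable C3 configuration because C6 is fixed.

## Compound list

1 | (triisopropylsilyl)acetylene | CC(C)[Si](C#C)(C(C)C)C(C)C | starting material
2 | allyl bromide | C=CCBr | starting material
3 | lithium (triisopropylsilyl)acetylide | [Li]C#C[Si](C(C)C)(C(C)C)C(C)C | intermediate (not isolated)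
4 | triisopropyl(pent-4-en-1-yn-1-yl)silane | C=CCC#C[Si](C(C)C)(C(C)C)C(C)C | intermediate
5 | cis-1,4-diacetoxycyclohex-2-ene (meso) | CC(=O)O[C@H]1CC[C@@H](OC(C)=O)C=C1 | starting material
6 | (1R,4S)-4-acetoxycyclohex-2-en-1-ol | O[C@H]1C=C[C@@H](OC(C)=O)CC1 | intermediate
7 | (4S)-4-acetoxycyclohex-2-en-1-one | O=C1C=C[C@@H](OC(C)=O)CC1 | intermediate
8 | (4S)-4-acetoxy-2-iodocyclohex-2-en-1-one | O=C1C(I)=C[C@@H](OC(C)=O)CC1 | intermediate
9 | 9-[5-(triisopropylsilyl)pent-4-yn-1-yl]-9-borabicyclo[3.3.1]nonane | CC(C)[Si](C#CCCCB1C2CCCC1CCC2)(C(C)C)C(C)C | intermediate (not isolated)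
10 | (4S)-4-acetoxy-2-[5-(triisopropylsilyl)pent-4-yn-1-yl]cyclohex-2-en-1-one | CC(C)[Si](C#CCCCC1=C[C@@H](OC(C)=O)CCC1=O)(C(C)C)C(C)C | intermediate
11 | (1S,4S)-4-acetoxy-2-[5-(triisopropylsilyl)pent-4-yn-1-yl]cyclohex-2-en-1-ol | CC(C)[Si](C#CCCCC1=C[C@@H](OC(C)=O)CC[C@@H]1O)(C(C)C)C(C)C | intermediate
12 | (1S)-2-[5-(triisopropylsilyl)pent-4-yn-1-yl]cyclohexa-2,4-dien-1-ol | CC(C)[Si](C#CCCCC1=CC=CC[C@@H]1O)(C(C)C)C(C)C | intermediate
13 | (1R,4R,7S)-1-[5-(triisopropylsilyl)pent-4-yn-1-yl]-2,3-dioxabicyclo[2.2.2]oct-5-en-7-ol | CC(C)[Si](C#CCCC[C@]1([C@@H](O)C2)C=C[C@@H]2OO1)(C(C)C)C(C)C | intermediate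
14 | (1R,4S,6S)-1-[5-(triisopropylsilyl)pent-4-yn-1-yl]-2,3-dioxabicyclo[2.2.2]octan-6-ol | CC(C)[Si](C#CCCC[C@]1([C@@H](O)C2)CC[C@@H]2OO1)(C(C)C)C(C)C | intermediate
15 | (1R,4S)-1-[5-(triisopropylsilyl)pent-4-yn-1-yl]-2,3-dioxabicyclo[2.2.2]octan-6-one | CC(C)[Si](C#CCCC[C@]1(C(=O)C2)CC[C@@H]2OO1)(C(C)C)C(C)C | intermediate
16 | (1R,5S)-1-[5-(triisopropylsilyl)pent-4-yn-1-yl]-2,6,7-trioxabicyclo[3.2.2]nonan-3-one | CC(C)[Si](C#CCCC[C@]1(OC(=O)C2)CC[C@@H]2OO1)(C(C)C)C(C)C | intermediate
17 | 2-[(3S,6R)-6-methoxy-6-[5-(triisopropylsilyl)pent-4-yn-1-yl]-1,2-dioxan-3-yl]acetic acid | CC(C)[Si](C#CCCC[C@]1(OC)CC[C@@H](CC(=O)O)OO1)(C(C)C)C(C)C | intermediate (not isolated)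
18 | methyl 2-[(3S,6R)-6-methoxy-6-[5-(triisopropylsilyl)pent-4-yn-1-yl]-1,2-dioxan-3-yl]acetate | CC(C)[Si](C#CCCC[C@]1(OC)CC[C@@H](CC(=O)OC)OO1)(C(C)C)C(C)C | intermediate
19 | methyl 2-[(3S,6R)-6-methoxy-6-(pent-4-yn-1-yl)-1,2-dioxan-3-yl]acetate | C#CCCC[C@]1(OC)CC[C@@H](CC(=O)OC)OO1 | intermediate
20 | undec-1-yne | CCCCCCCCCC#C | starting material
21 | chlorobis(cyclopentadienyl)[(E)-undec-1-en-1-yl]zirconium | CCCCCCCCC/C=C/[Zr](Cl)(C1C=CC=C1)C1C=CC=C1 | intermediate (not isolated)
22 | (E)-1-iodoundec-1-ene | CCCCCCCCC/C=C/I | intermediate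
23 | methyl 2-[(3S,6R)-6-[(6E)-hexadec-6-en-4-yn-1-yl]-6-methoxy-1,2-dioxan-3-yl]acetate | CCCCCCCCC/C=C/C#CCCC[C@]1(OC)CC[C@@H](CC(=O)OC)OO1 | intermediate
24 | 2-[(3S,6R)-6-[(6E)-hexadec-6-en-4-yn-1-yl]-6-methoxy-1,2-dioxan-3-yl]acetic acid | CCCCCCCCC/C=C/C#CCCC[C@]1(OC)CC[C@@H](CC(=O)O)OO1 | target

## Step count and least certain steps

Total step count: 16. Longest linear sequence: 14 steps (steps 2 to 13, then 15 and 16, from 5).

**Step 8 (key step).** The most likely failure is insufficient facial selectivity, with oxygen arriving on the face anti to the hydroxyl because one hydrogen bond is a weak bias. Diversion into the ene mode and acid-triggered dehydration of the dienol to the arene are the other risks.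
Fallback: hand the facial control to steric shielding.
- Setting out from 10, reduction with the (S)-configured CBS catalyst should give the epimeric carbinol (1R,4S)-4-acetoxy-2-[5-(triisopropylsilyl)pent-4-yn-1-yl]cyclohex-2-en-1-ol F1.
- F1 is eliminated as in step 7 to (1R)-2-[5-(triisopropylsilyl)pent-4-yn-1-yl]cyclohexa-2,4-dien-1-ol F2.
- F2 is silylated (TBSCl, imidazole) to tert-butyldimethyl({(1R)-2-[5-(triisopropylsilyl)pent-4-yn-1-yl]cyclohexa-2,4-dien-1-yl}oxy)silane F3.
- A bulky pseudo-axial silyloxy group blocks its own face, so photo-oxygenation should now occur anti to it and give (1R,4R,7R)-7-(tert-butyldimethylsilyloxy)-1-[5-(triisopropylsilyl)pent-4-yn-1-yl]-2,3-dioxabicyclo[2.2.2]oct-5-ene F4, which has the bridgehead configurations of 13.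
- Diimide reduction to (1R,4S,6R)-6-(tert-butyldimethylsilyloxy)-1-[5-(triisopropylsilyl)pent-4-yn-1-yl]-2,3-dioxabicyclo[2.2.2]octane F5, desilylation with HF·pyridine to (1R,4S,6R)-1-[5-(triisopropylsilyl)pent-4-yn-1-yl]-2,3-dioxabicyclo[2.2.2]octan-6-ol F6 and Dess–Martin oxidation bring the material back to the route at 15.

**Step 7.** The elimination may take a hydrogen from the side-chain methylene or from C1 instead of C5. A palladium hydride may isomerise the dienol to a ketone, or the dienol may lose water and aromatise on heating.
Fallback: replace the π-allyl pathway by an elimination whose direction is fixed by structure, since a leaving group on C4 has β-hydrogens only on C5.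
- Setting out from 11, the carbinol is silylated (Et3SiCl, imidazole) to (1S,4S)-3-[5-(triisopropylsilyl)pent-4-yn-1-yl]-4-(triethylsilyloxy)cyclohex-2-en-1-yl acetate F7.
- The acetate is removed (K2CO3, MeOH) to give (1S,4S)-3-[5-(triisopropylsilyl)pent-4-yn-1-yl]-4-(triethylsilyloxy)cyclohex-2-en-1-ol F8.
- The free alcohol is dehydrated by syn-elimination with the Burgess reagent to triethyl({(1S)-2-[5-(triisopropylsilyl)pent-4-yn-1-yl]cyclohexa-2,4-dien-1-yl}oxy)silane F9.
- Brief treatment with buffered Bu4NF at low temperature removes the O-silyl group much faster than the C-silyl group and returns to the route at 12.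

**Step 11.** The methylene may migrate in competition with the peroxy-bearing bridgehead, whose oxygen is a poorer donor than an ether oxygen. The acyloxy peroxyketal product may also decompose under the acidic by-product.
Fallback: cleave the same C1–C(=O) bond by a Beckmann fragmentation, which is driven by the cation-stabilising oxygen on C1.
- Setting out from 15, oximation (NH2OH·HCl, NaOAc) should give (1R,4S,6E)-1-[5-(triisopropylsilyl)pent-4-yn-1-yl]-2,3-dioxabicyclo[2.2.2]octan-6-one oxime F10, with the hydroxyl anti to the quaternary carbon.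
- Tosylation gives its O-(p-toluenesulfonyl) derivative F11.
- In methanol F11 should fragment to a nitrile and a peroxycarbenium ion, which the solvent traps to give 2-[(3S,6R)-6-methoxy-6-[5-(triisopropylsilyl)pent-4-yn-1-yl]-1,2-dioxan-3-yl]acetonitrile F12.
- Half-reduction with DIBAL-H at −78 °C gives 2-[(3S,6R)-6-methoxy-6-[5-(triisopropylsilyl)pent-4-yn-1-yl]-1,2-dioxan-3-yl]acetaldehyde F13.
- Pinnick oxidation returns to the route at 17, which is esterified as in the second stage of step 12.

**Step 12.** Kinetic capture of the peroxycarbenium ion may give the epimer with equatorial methoxy. Esterification may be incomplete, or the Brønsted acid may cleave the O–O bond over the time needed for equilibration.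
Fallback: generate the peroxycarbenium ion under aprotic Lewis-acid conditions and deliver the methoxy group from a silyl ether under kinetic axial attack.
- Setting out from 16, methoxytrimethylsilane with catalytic trimethylsilyl triflate in CH2Cl2 at −78 °C should give trimethylsilyl 2-[(3S,6R)-6-methoxy-6-[5-(triisopropylsilyl)pent-4-yn-1-yl]-1,2-dioxan-3-yl]acetate F14.
- Aqueous work-up hydrolyses F14 to 17.
- Methylation with (trimethylsilyl)diazomethane then rejoins the route at 18.

## Further compounds

F1 | step 8 | (1R,4S)-4-acetoxy-2-[5-(triisopropylsilyl)pent-4-yn-1-yl]cyclohex-2-en-1-ol | CC(C)[Si](C#CCCCC1=C[C@@H](OC(C)=O)CC[C@H]1O)(C(C)C)C(C)C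
F2 | step 8 | (1R)-2-[5-(triisopropylsilyl)pent-4-yn-1-yl]cyclohexa-2,4-dien-1-ol | CC(C)[Si](C#CCCCC1=CC=CC[C@H]1O)(C(C)C)C(C)C
F3 | step 8 | tert-butyldimethyl({(1R)-2-[5-(triisopropylsilyl)pent-4-yn-1-yl]cyclohexa-2,4-dien-1-yl}oxy)silane | CC(C)[Si](C#CCCCC1=CC=CC[C@H]1O[Si](C)(C)C(C)(C)C)(C(C)C)C(C)C
F4 | step 8 | (1R,4R,7R)-7-(tert-butyldimethylsilyloxy)-1-[5-(triisopropylsilyl)pent-4-yn-1-yl]-2,3-dioxabicyclo[2.2.2]oct-5-ene | CC(C)[Si](C#CCCC[C@]1([C@H](O[Si](C)(C)C(C)(C)C)C2)C=C[C@@H]2OO1)(C(C)C)C(C)C
F5 | step 8 | (1R,4S,6R)-6-(tert-butyldimethylsilyloxy)-1-[5-(triisopropylsilyl)pent-4-yn-1-yl]-2,3-dioxabicyclo[2.2.2]octane | CC(C)[Si](C#CCCC[C@]1([C@H](O[Si](C)(C)C(C)(C)C)C2)CC[C@@H]2OO1)(C(C)C)C(C)C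
F6 | step 8 | (1R,4S,6R)-1-[5-(triisopropylsilyl)pent-4-yn-1-yl]-2,3-dioxabicyclo[2.2.2]octan-6-ol | CC(C)[Si](C#CCCC[C@]1([C@H](O)C2)CC[C@@H]2OO1)(C(C)C)C(C)C
F7 | step 7 | (1S,4S)-3-[5-(triisopropylsilyl)pent-4-yn-1-yl]-4-(triethylsilyloxy)cyclohex-2-en-1-yl acetate | CC(C)[Si](C#CCCCC1=C[C@@H](OC(C)=O)CC[C@@H]1O[Si](CC)(CC)CC)(C(C)C)C(C)C
F8 | step 7 | (1S,4S)-3-[5-(triisopropylsilyl)pent-4-yn-1-yl]-4-(triethylsilyloxy)cyclohex-2-en-1-ol | CC(C)[Si](C#CCCCC1=C[C@@H](O)CC[C@@H]1O[Si](CC)(CC)CC)(C(C)C)C(C)C
F9 | step 7 | triethyl({(1S)-2-[5-(triisopropylsilyl)pent-4-yn-1-yl]cyclohexa-2,4-dien-1-yl}oxy)silane | CC(C)[Si](C#CCCCC1=CC=CC[C@@H]1O[Si](CC)(CC)CC)(C(C)C)C(C)C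
F10 | step 11 | (1R,4S,6E)-1-[5-(triisopropylsilyl)pent-4-yn-1-yl]-2,3-dioxabicyclo[2.2.2]octan-6-one oxime | CC(C)[Si](C#CCCC[C@]1(/C(=N/O)C2)CC[C@@H]2OO1)(C(C)C)C(C)C
F11 | step 11 | (1R,4S,6E)-1-[5-(triisopropylsilyl)pent-4-yn-1-yl]-2,3-dioxabicyclo[2.2.2]octan-6-one O-(p-toluenesulfonyl)oxime | CC(C)[Si](C#CCCC[C@]1(/C(=N/OS(=O)(=O)c3ccc(C)cc3)C2)CC[C@@H]2OO1)(C(C)C)C(C)C
F12 | step 11 | 2-[(3S,6R)-6-methoxy-6-[5-(triisopropylsilyl)pent-4-yn-1-yl]-1,2-dioxan-3-yl]acetonitrile | CC(C)[Si](C#CCCC[C@]1(OC)CC[C@@H](CC#N)OO1)(C(C)C)C(C)C
F13 | step 11 | 2-[(3S,6R)-6-methoxy-6-[5-(triisopropylsilyl)pent-4-yn-1-yl]-1,2-dioxan-3-yl]acetaldehyde | CC(C)[Si](C#CCCC[C@]1(OC)CC[C@@H](CC=O)OO1)(C(C)C)C(C)C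
F14 | step 12 | trimethylsilyl 2-[(3S,6R)-6-methoxy-6-[5-(triisopropylsilyl)pent-4-yn-1-yl]-1,2-dioxan-3-yl]acetate | CC(C)[Si](C#CCCC[C@]1(OC)CC[C@@H](CC(=O)O[Si](C)(C)C)OO1)(C(C)C)C(C)C
A1 | alternative 1 | 1-bromohept-6-yn-2-one | BrCC(=O)CCCC#C
A2 | alternative 1 | methyl but-3-enoate | C=CCC(=O)OC
A3 | alternative 1 | dioxygen | O=O
A4 | alternative 1 | methyl 2-[(3S,6R)-6-hydroxy-6-(pent-4-yn-1-yl)-1,2-dioxan-3-yl]acetate (drawn as the required enantiomer; formed as the racemate) | C#CCCC[C@]1(O)CC[C@@H](CC(=O)OC)OO1
A5 | alternative 2 | tert-butyl{[(3R)-3-({(3R)-3-methoxy-8-(triisopropylsilyl)oct-1-en-7-yn-3-yl}peroxy)pent-4-en-1-yl]oxy}diphenylsilane | CC(C)[Si](C#CCCC[C@](OC)(C=C)OO[C@@H](C=C)CCO[Si](c1ccccc1)(c1ccccc1)C(C)(C)C)(C(C)C)C(C)C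
A6 | alternative 2 | (3R,6R)-6-[2-(tert-butyldiphenylsilyloxy)ethyl]-3-methoxy-3-[5-(triisopropylsilyl)pent-4-yn-1-yl]-3,6-dihydro-1,2-dioxine | CC(C)[Si](C#CCCC[C@]1(OC)C=C[C@@H](CCO[Si](c2ccccc2)(c2ccccc2)C(C)(C)C)OO1)(C(C)C)C(C)C
A7 | alternative 3 | (4S)-4-benzyl-3-[(2E)-3-{[1-bromo-3-methoxy-8-(triisopropylsilyl)oct-7-yn-3-yl]peroxy}prop-2-enoyl]-1,3-oxazolidin-2-one (ketal carbon drawn in the required sense) | CC(C)[Si](C#CCCC[C@](OC)(CCBr)OO/C=C/C(=O)N1[C@@H](Cc2ccccc2)COC1=O)(C(C)C)C(C)C
A8 | alternative 3 | (4S)-4-benzyl-3-{2-[(3S,6R)-6-methoxy-6-[5-(triisopropylsilyl)pent-4-yn-1-yl]-1,2-dioxan-3-yl]acetyl}-1,3-oxazolidin-2-one | CC(C)[Si](C#CCCC[C@]1(OC)CC[C@@H](CC(=O)N2[C@@H](Cc3ccccc3)COC2=O)OO1)(C(C)C)C(C)C
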